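The runs stem from a simulated flask from invented constants; noise was put on by code.

- No constant of this chemistry was given, so I read one from the dawn run in the way a bench chemist reads a straight line: D reached 34.2 % of 15 mM of Q by 15.0 min, a mean pace of 0.342 mM/min.

| flask | Q | G | J | remark | time | volume of the second phase over the first |
|---|---|---|---|---|---|---|
| dawn | 15 mM | 25.2 mM | 0.63 mM | run made earlier |  |  |
| ochre | 14 mM | 40.0 mM | 0.63 mM |  | 25 min | 1.0 |
| green | 30 mM | 25.2 mM | 0.30 mM |  | 25 min | 1.0 |
| red | 14 mM | 25.2 mM | 0.63 mM |  | 25 min | 1.0 |
| violet | 14 mM | 12.0 mM | 2.0 mM |  | 25 min | 1.0 |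

dawn run (percent of the Q charged)

| time / min | D / % | Q / % |
|---|---|---|
| 1.33 | 4.3 | 90.7 |
| 2.00 | 5.7 | 86.8 |
| 3.00 | 7.5 | 81.0 |
| 4.00 | 11.5 | 76.8 |
| 6.00 | 16.0 | 66.9 |
| 10.0 | 26.2 | 55.6 |
| 15.0 | 34.2 | 48.4 |

(readings scatter by 1 percentage point)

* the flasks by amount of D, in percent of the Q charged, highest first, at 25 min (ochre / green / red / violet)
* the amount of D, in percent of the Q charged of the flask you put first, at 25 min
* the amount of D, in percent of the Q charged of the flask you put last, at 25 min

- charges count per volume of the first phase; a concentration in a rate is the amount of a species over the volume of its own phase; every rate counts per litre of the first phase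
- the earlier runs hold the two phases in the same ratio of volumes as the flask asked about
- no earlier run changes the charge of J; that part of a forecast is a guess

- I took the pace as fixed, a zero-order rule in Q, because the dawn pace went from 0.431 mM/min up to 4.00 min to 0.368 mM/min up to 10.0 min, keeping a factor 0.854 while the Q reading kept 0.724, so D held up better than Q; with a scatter of 1 percentage point this is a reading, not a proof.
- I scaled the pace with the charges of G and J, which is a guess because the dawn run varied neither, and for ochre that gave 0.543 mM/min and 25.8 min, which I call the clearing time, the Q charge over the pace, so that the asked time over the clearing time is the share of Q turned to D.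
- My reckoning gave ochre 96.9 % and red 61.1 % of their Q as D, and green a clearing time of 184 min, hence 13.6 %.
- The rule stops where that ratio reaches one, and ochre stood at 0.969, on the border, so I held its figure as the high side.
- In my reckoning violet crossed a second border: taking one G per D, its scaled pace asked for 1.08 times its G charge, and G, charged below Q, is by those charges the limiting reagent of violet, so I gave violet no figure.
- The forecast gave ochre > red > violet > green, with 58 % for ochre (range 50 % to 68 %) and 23 % for green (range 16 % to 29 %), saying “I assume the rate is first order in J and G, with G consumed”; my ochre stood above its figure and my green below.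

    J + G ⇌ E + X (K = 1.20, k = 29.0 /M/min)
    Q + E → D + J (k = 4200 /M/min)
    2 J → L (k = 18.0 /M/min)
    Q ⇌ Z (K = 0.330, k = 0.0520 /min)

- The flasks gave ochre > red > violet > green, with ochre at 83.1 %, 14 points under its clearing-time figure, and green at 14.6 %, 1.1 points above its own. For the neighbour of ochre charged with 56 mM of Q, I reckoned a clearing time of 103 min, so 24.2 % of its Q as D by 25.0 min, and that flask held 21.6 % of D with 58.3 % of its charge still standing as Q.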